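The numbers of this flask come from no measurement, and the outcome is calculated.

We decide to count each flask not in hours but in relaxation times of the step from substrate to target, as many as its decaying catalyst can deliver within the run.

| setting | Monday's | Saturday's | Friday's | Tuesday's |
|---|---|---|---|---|
| substrate | 13 mM | 13 mM | 13 mM | 13 mM |
| free catalyst | 65 µM | 65 µM | 65 µM | 65 µM |
| temperature | 60 °C | 20 °C | 40 °C | 80 °C |
| time | 3.0 h | 3.0 h | 3.0 h | 3.0 h |

    substrate + free catalyst ⇌ target + free catalyst, rate k1*[substrate]*[free catalyst] forward; the back reaction follows from the equilibrium constant (K1 = 0.293, k1 = 32.0 M⁻¹ s⁻¹, Ea1 = 55.0 kJ mol⁻¹, ΔH1 = −39.0 kJ mol⁻¹)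
    isomer of the product A + free catalyst ⇌ isomer of the product B + free catalyst, rate k2*[free catalyst]*[isomer of the product A] forward; the back reaction follows from the equilibrium constant (K2 = 1.6, k2 = 3.97 M⁻¹ s⁻¹, Ea2 = 64.0 kJ mol⁻¹, ΔH2 = −17.0 kJ mol⁻¹)
    free catalyst → spent catalyst (k3 = 0.00147 s⁻¹, Ea3 = 90.0 kJ mol⁻¹)
    target + free catalyst ⇌ isomer of the product A + free catalyst, rate k4*[free catalyst]*[target] forward; the back reaction follows from the equilibrium constant (K4 = 0.536, k4 = 0.759 M⁻¹ s⁻¹, Ea4 = 38.0 kJ mol⁻¹, ΔH4 = 27.0 kJ mol⁻¹)
    (constants at 80 °C)

- the constants hold at 80 °C; other temperatures follow from the activation energies and enthalpies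

1. the flask that comes out highest in amount of target, in percent of the substrate charged, or "all alike" when all lie within 1.5 percentage points (Monday's / Saturday's / Friday's / Tuesday's / all alike)
2. target at the end, in percent of the substrate charged, Monday's
3. target at the end, in percent of the substrate charged, Saturday's
4. target at the end, in percent of the substrate charged, Friday's
5. target at the end, in percent of the substrate charged, Tuesday's

Take Friday's flask in slow motion. In the first instants Friday's flask holds substrate and free catalyst, so the first step is where the substrate goes, while the catalyst begins to decay. At 40 °C its equilibrium constant is 1.60, and our zero is the even split: a constant of 1 would put half of the substrate across, so Friday's balance lies above that, at a share K/(1+K) of 61.5 %. In the middle, target is there to be taken on, but in Friday's flask the forward constant of the first step is 20.1 times that of the step from target to isomer of the product A, so we reckon the first step by itself and count what it makes, target and its isomers, as one pool. Meanwhile the clock slows. Free catalyst has a half-life of 6.57 h in Friday's flask, longer than the run, and its decay shortens 3.0 h to a working time, (1−exp(−decay constant × time))/decay constant, of 2.57 h. The approach to balance is pseudo-first-order, with constant forward constant × catalyst charge × (1+1/K), here 1.11 h⁻¹. The product of this constant and the working time is the relaxation count, 2.86 for Friday's. For the end of Friday's run we then reckon the pool at K/(1+K) × (1−exp(−count)), which is 58.0 %.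

The same two numbers serve the other flasks. Tuesday's catalyst has a half-life of 0.131 h, far under the run, yet its count is 6.24; with a constant of 0.293 we reckon the pool at 22.6 %. Monday's has constant 0.650 and count 6.75, giving 39.4 %. Saturday's has the high constant 4.44 but a count of 0.586, giving 36.2 %. We commit to Friday's as highest, with target a little under each pool.

The forecast also names Friday's, with 38.1 % for Monday's, 35.9 % for Saturday's, 55.6 % for Friday's and 22.4 % for Tuesday's, on the ground that catalyst exposure “sets the progress in each flask”. Its Friday's figure stands under our pool, since it is a figure for target after a loss.

The simulation gives Friday's as highest, with target at 55.8 % in Friday's, 38.1 % in Monday's, 35.6 % in Saturday's and 22.4 % in Tuesday's. The forecast names the right flask and stands within the tolerance on each figure, and Friday's pool of target and its isomers comes to 58.7 %.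

A share and a count need no integration. Take the neighbour of Friday's charged with 0.016 mM of free catalyst. Its working time stays the same, and it ends with 27.1 % of its catalyst spent, as Friday's does with 27.1 %. The count simply falls with the charge, to 0.704, and the same share of 61.5 % then gives 31.1 %. That neighbour ends with 68.9 % of substrate and 30.8 % of target.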